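**Retrosynthetic overview**

1. The target is a 2-methoxy-1,4-benzoquinone (ring A: C1=O, C2–OMe, C3–H, C4=O, C5–O-aryl, C6–CH2CH2-aryl). Its C5 oxygen (to ring D) and C6 ethylene (to ring B) are joined through ring D–CH2CH2–ring C–O–ring B in an 18-membered ring.
2. Enabling feature: C4–C5 of ring A is a two-carbon unit hanging on the ring D oxygen, and C6–C1–C2–C3 is a four-carbon unit with vicinal oxygens (C1, C2) hanging on the ring B ethylene. These units are the two ends of one open chain, so a single [4+2] that forms C3–C4 and C5–C6 closes ring A and the macrocycle together.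
3. Key disconnection: ring A at the phenol level (C4–H) goes back to a 5-benzyloxy-4-methoxy-2-pyrone (pyrone C3, C4, C5, C6 become ring A C3, C2, C1, C6; the lactone bridge leaves as CO2) and an (E)-β-aryloxyvinyl sulfone (the sulfonyl group activates and then leaves as sulfinic acid).
4. The open-chain precursor comes from a Chan–Lam ether (ring B–O–ring C), a Wittig olefination and hydrogenation (ring C–CH2CH2–ring D), a pyrone annulation on a Weinreb amide, and an oxa-Michael addition to an ethynyl sulfone.
5. Order of ring formation: rings B, C and D are bought; the temporary pyrone forms in step 7; ring A and the 18-membered ring form together in step 9; ring A is raised to the quinone in step 11.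

Key step: step 9

Remark: the target has no stereocentre; one alkene mixture and the sp3 centres of three in-flask intermediates are erased later in the route, so their SMILES carry no configuration.

**Route**

Step 1
Reactants: 1 4-(benzyloxy)-3-hydroxybenzaldehyde; 2 [4-(3-methoxy-3-oxopropyl)phenyl]boronic acid
Product: 3 methyl 3-{4-[2-(benzyloxy)-5-formylphenoxy]phenyl}propanoate
Conditions: Cu(OAc)2 (20 mol %), pyridine, 4 Å MS, CH2Cl2, O2 (1 atm), rt
Reagents that add atoms: none
Why: Chan–Lam oxidative O-arylation should join the ortho-alkoxy phenol and the arylboronic acid at room temperature without touching the aldehyde or the ester, which sets the ring B–O–ring C ether with the ring C pattern of the target.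

Step 2
Reactants: 4 3-(hydroxymethyl)phenol
Product: 5 (3-hydroxybenzyl)triphenylphosphonium bromide
Conditions: PPh3·HBr, MeCN, reflux
Reagents that add atoms: triphenylphosphine hydrobromide, Br.c1ccc(cc1)P(c1ccccc1)c1ccccc1
Why: Acid-promoted substitution of the benzylic alcohol by bromide followed by quaternisation of PPh3 should give the phosphonium salt in one pot while the phenol stays free.

Step 3
Reactants: 3 methyl 3-{4-[2-(benzyloxy)-5-formylphenoxy]phenyl}propanoate; 5 (3-hydroxybenzyl)triphenylphosphonium bromide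
Product: 6 methyl 3-(4-{2-(benzyloxy)-5-[2-(3-hydroxyphenyl)ethenyl]phenoxy}phenyl)propanoate (E/Z mixture)
Conditions: 5, LiN(SiMe3)2 (2.1 equiv), THF, 0 °C; then 3, −78 °C to rt
Reagents that add atoms: none
Why: Wittig olefination of the aryl aldehyde with the semi-stabilised benzyl ylide (the phenol is masked as its phenoxide by the second equivalent of base) should build the ring C–ring D two-carbon bridge without attack on the ester.

Step 4
Reactants: 6 methyl 3-(4-{2-(benzyloxy)-5-[2-(3-hydroxyphenyl)ethenyl]phenoxy}phenyl)propanoate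
Product: 7 methyl 3-(4-{2-(benzyloxy)-5-[2-(3-hydroxyphenyl)ethyl]phenoxy}phenyl)propanoate
Conditions: H2 (3 atm), RhCl(PPh3)3 (5 mol %), PhH/EtOH, 40 °C
Reagents that add atoms: none
Why: Homogeneous hydrogenation with RhCl(PPh3)3 should saturate both stilbene isomers without hydrogenolysis of the aryl benzyl ether.

Step 5
Reactants: 7 methyl 3-(4-{2-(benzyloxy)-5-[2-(3-hydroxyphenyl)ethyl]phenoxy}phenyl)propanoate
Product: 8 3-(4-{2-(benzyloxy)-5-[2-(3-hydroxyphenyl)ethyl]phenoxy}phenyl)-N-methoxy-N-methylpropanamide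
Conditions: MeNH(OMe)·HCl, i-PrMgCl (4 equiv), THF, −20 to 0 °C
Reagents that add atoms: N,O-dimethylhydroxylamine hydrochloride, CNOC.Cl
Why: Aminolysis of the methyl ester by the magnesium amide of N,O-dimethylhydroxylamine should give the Weinreb amide, with the phenol carried as its magnesium phenoxide.

Step 6
Reactants: 9 ethyl 4-(benzyloxy)-3-oxobutanoate
Product: 10 ethyl (2E)-4-(benzyloxy)-3-methoxybut-2-enoate
Conditions: HC(OMe)3, H2SO4 (cat.), rt
Reagents that add atoms: trimethyl orthoformate, COC(OC)OC
Why: Acid-catalysed enol ether formation from the β-keto ester with the orthoformate should give the thermodynamic (E)-β-methoxy enoate, which carries the future ring A methoxy group and places the benzyloxymethyl carbon cis to the ester for lactonisation.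

Step 7
Reactants: 8 3-(4-{2-(benzyloxy)-5-[2-(3-hydroxyphenyl)ethyl]phenoxy}phenyl)-N-methoxy-N-methylpropanamide; 10 ethyl (2E)-4-(benzyloxy)-3-methoxybut-2-enoate
Product: 12 5-(benzyloxy)-6-[2-(4-{2-(benzyloxy)-5-[2-(3-hydroxyphenyl)ethyl]phenoxy}phenyl)ethyl]-4-methoxy-2H-pyran-2-one, via keto enoate 11 (not isolated)
Conditions: 10, LiN(i-Pr)2, THF, −78 °C; then lithium phenoxide of 8 (8 + LiN(i-Pr)2), −78 to 0 °C; AcOH; then DBU (cat.), PhMe, 80 °C
Reagents that add atoms: none
Why: The lithium dienolate of the β-methoxy enoate should be acylated at its γ-carbon by the Weinreb amide (vinylogous Claisen-type acylation through a chelated tetrahedral intermediate), and the δ-keto ester 11 should then enolise and lactonise onto the cis ester to give the 4-methoxy-2-pyrone.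

Step 8
Reactants: 12 5-(benzyloxy)-6-[2-(4-{2-(benzyloxy)-5-[2-(3-hydroxyphenyl)ethyl]phenoxy}phenyl)ethyl]-4-methoxy-2H-pyran-2-one; 13 1-(ethynylsulfonyl)-4-methylbenzene
Product: 14 5-(benzyloxy)-6-{2-[4-(2-(benzyloxy)-5-{2-[3-({(E)-2-[(4-methylphenyl)sulfonyl]ethenyl}oxy)phenyl]ethyl}phenoxy)phenyl]ethyl}-4-methoxy-2H-pyran-2-one
Conditions: N-methylmorpholine (cat.), CH2Cl2, 0 °C to rt
Reagents that add atoms: none
Why: Amine-catalysed oxa-Michael addition of the only free phenol to the ethynyl sulfone should give the (E)-β-aryloxyvinyl sulfone under conditions that leave the pyrone untouched.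

Step 9
Reactants: 14 5-(benzyloxy)-6-{2-[4-(2-(benzyloxy)-5-{2-[3-({(E)-2-[(4-methylphenyl)sulfonyl]ethenyl}oxy)phenyl]ethyl}phenoxy)phenyl]ethyl}-4-methoxy-2H-pyran-2-one
Product: 17 macrocyclic ring A arene bis(benzyl ether) (ring A: 1-OBn 2-OMe 3-H 4-H 5-O-ring D 6-CH2CH2-ring B; ring C OBn), via bridged lactone 15 (not isolated), via cyclohexadiene 16 (not isolated)
Conditions: 1,2-dichlorobenzene (1 mM, slow addition), BHT, 180 °C
Reagents that add atoms: none
Why: On heating, the electron-rich 4,5-dialkoxy-2-pyrone should act as the diene (termini C3 and C6) toward the tethered vinyl sulfone in a normal-demand Diels–Alder reaction to give bridged lactone 15, which loses CO2 by retro-Diels–Alder to cyclohexadiene 16 and then p-toluenesulfinic acid to give benzene ring A, so that the ring A bonds C3–C4 and C5–C6 are both made here. The closest known reaction type is the 2-pyrone/vinyl sulfone Diels–Alder, decarboxylation and sulfinate-elimination cascade, in which the vinyl sulfone is an alkyne equivalent and which is known in intramolecular, cyclophane-forming form. Ring A closes by [4+2] cycloaddition followed by cycloreversion, and the 18-membered ring closes in the same cycloaddition as an end-to-end union of the chain termini, because the dienophile sits on the ring D oxygen and the diene on the ring B ethylene. No stereocentre survives, since the four sp3 centres of 15 (any endo/exo or E/Z mixture) are erased on aromatisation. The step needs regioselectivity (aryloxy carbon to pyrone C6), which the sulfonyl group should secure by making the aryloxy-bearing β-carbon the electrophilic end that pairs with C6, the nucleophilic carbon of the 5-benzyloxy enol ether, while the sulfonyl-bearing carbon goes to C3 as is usual for acceptor-substituted alkenes and 2-pyrones; it also needs loss of sulfinate and not of aryloxide, which base-free conditions should favour through ionisation at the sulfonyl carbon to a methoxy-stabilised cyclohexadienyl cation. High dilution should favour ring closure over oligomerisation.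

Step 10
Reactants: 17 macrocyclic ring A arene bis(benzyl ether)
Product: 18 macrocyclic diphenol (ring A: 1-OH 2-OMe 4-H; ring C OH)
Conditions: H2 (1 atm), Pd/C, EtOAc/MeOH, rt
Reagents that add atoms: none
Why: Hydrogenolysis over Pd/C should cleave both aryl benzyl ethers, and the macrocycle holds no other reducible group.

Step 11
Reactants: 18 macrocyclic diphenol
Product: 19 target quinone CNP0332646.0
Conditions: O2 (1 atm), Co(salen) [Co(C16H14N2O2)] (10 mol %), MeCN, rt
Reagents that add atoms: dioxygen, O=O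
Why: Co(salen)-catalysed aerobic oxidation of a 2,6-disubstituted phenol with a free para position should give the para-quinone (new C4 carbonyl), whereas the ring C phenol has its para position blocked by the ethylene bridge and cannot form a para-quinone.

**Compound list**

1 | 4-(benzyloxy)-3-hydroxybenzaldehyde | O=Cc1ccc(OCc2ccccc2)c(O)c1 | starting material
2 | [4-(3-methoxy-3-oxopropyl)phenyl]boronic acid | COC(=O)CCc1ccc(cc1)B(O)O | starting material
3 | methyl 3-{4-[2-(benzyloxy)-5-formylphenoxy]phenyl}propanoate | COC(=O)CCc1ccc(cc1)Oc1cc(C=O)ccc1OCc1ccccc1 | intermediate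
4 | 3-(hydroxymethyl)phenol (3-hydroxybenzyl alcohol) | OCc1cccc(O)c1 | starting material
5 | (3-hydroxybenzyl)triphenylphosphonium bromide | [Br-].Oc1cccc(C[P+](c2ccccc2)(c2ccccc2)c2ccccc2)c1 | intermediate
6 | methyl 3-(4-{2-(benzyloxy)-5-[2-(3-hydroxyphenyl)ethenyl]phenoxy}phenyl)propanoate, E/Z mixture | COC(=O)CCc1ccc(cc1)Oc1cc(C=Cc2cccc(O)c2)ccc1OCc1ccccc1 | intermediate
7 | methyl 3-(4-{2-(benzyloxy)-5-[2-(3-hydroxyphenyl)ethyl]phenoxy}phenyl)propanoate | COC(=O)CCc1ccc(cc1)Oc1cc(CCc2cccc(O)c2)ccc1OCc1ccccc1 | intermediate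
8 | 3-(4-{2-(benzyloxy)-5-[2-(3-hydroxyphenyl)ethyl]phenoxy}phenyl)-N-methoxy-N-methylpropanamide | CON(C)C(=O)CCc1ccc(cc1)Oc1cc(CCc2cccc(O)c2)ccc1OCc1ccccc1 | intermediate
9 | ethyl 4-(benzyloxy)-3-oxobutanoate | CCOC(=O)CC(=O)COCc1ccccc1 | starting material
10 | ethyl (2E)-4-(benzyloxy)-3-methoxybut-2-enoate | CCOC(=O)/C=C(/OC)COCc1ccccc1 | intermediate
11 | ethyl (2E)-4-(benzyloxy)-7-(4-{2-(benzyloxy)-5-[2-(3-hydroxyphenyl)ethyl]phenoxy}phenyl)-3-methoxy-5-oxohept-2-enoate, racemic at C4, not isolated | CCOC(=O)/C=C(/OC)C(OCc1ccccc1)C(=O)CCc1ccc(cc1)Oc1cc(CCc2cccc(O)c2)ccc1OCc1ccccc1 | intermediate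
12 | 5-(benzyloxy)-6-[2-(4-{2-(benzyloxy)-5-[2-(3-hydroxyphenyl)ethyl]phenoxy}phenyl)ethyl]-4-methoxy-2H-pyran-2-one | COC1=CC(=O)OC(CCc2ccc(cc2)Oc2cc(CCc3cccc(O)c3)ccc2OCc2ccccc2)=C1OCc1ccccc1 | intermediate
13 | 1-(ethynylsulfonyl)-4-methylbenzene (ethynyl p-tolyl sulfone) | Cc1ccc(cc1)S(=O)(=O)C#C | starting material
14 | 5-(benzyloxy)-6-{2-[4-(2-(benzyloxy)-5-{2-[3-({(E)-2-[(4-methylphenyl)sulfonyl]ethenyl}oxy)phenyl]ethyl}phenoxy)phenyl]ethyl}-4-methoxy-2H-pyran-2-one | COC1=CC(=O)OC(CCc2ccc(cc2)Oc2cc(CCc3cccc(O/C=C/S(=O)(=O)c4ccc(C)cc4)c3)ccc2OCc2ccccc2)=C1OCc1ccccc1 | intermediate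
15 | bridged lactone: 2-oxabicyclo[2.2.2]oct-7-en-3-one cycloadduct of 14 (pyrone C3 bonded to the sulfonyl-bearing carbon, pyrone C6 to the aryloxy-bearing carbon), racemic diastereomer mixture, not isolated | COC1=C(OCc4ccccc4)C23CCc4ccc(cc4)Oc4cc(ccc4OCc4ccccc4)CCc4cccc(c4)OC3C(S(=O)(=O)c3ccc(C)cc3)C1C(=O)O2 | intermediate
16 | macrocyclic cyclohexa-1,3-diene from 15 after loss of CO2 (sp3 carbons: CH–SO2Tol next to ring A C3, CH–O–ring D next to ring A C6), not isolated | COC1=CC(S(=O)(=O)c2ccc(C)cc2)C2Oc3cccc(c3)CCc3ccc(OCc4ccccc4)c(c3)Oc3ccc(cc3)CCC2=C1OCc1ccccc1 | intermediate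
17 | macrocycle with benzene ring A (C1–OBn, C2–OMe, C3–H, C4–H, C5–O–ring D, C6–CH2CH2–ring B) and ring C benzyl ether | COc1ccc2c(CCc3ccc(cc3)Oc3cc(ccc3OCc3ccccc3)CCc3cccc(c3)O2)c1OCc1ccccc1 | intermediate
18 | macrocyclic diphenol (ring A: C1–OH, C2–OMe, C3–H, C4–H, C5–O–ring D, C6–CH2CH2–ring B; ring C–OH free) | COc1ccc2c(CCc3ccc(cc3)Oc3cc(ccc3O)CCc3cccc(c3)O2)c1O | intermediate
19 | CNP0332646.0, macrocyclic 2-methoxy-1,4-benzoquinone (ring A: C1=O, C2–OMe, C3–H, C4=O, C5–O–ring D, C6–CH2CH2–ring B) | COC1=CC(=O)C2=C(CCc3ccc(cc3)Oc3cc(ccc3O)CCc3cccc(c3)O2)C1=O | target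

**Step count and risks**

Total step count: 11. Longest linear sequence: 9 steps (steps 1, 3, 4, 5, 7, 8, 9, 10, 11).

Steps most likely to fail:

1. Step 9. At the dilution needed for ring closure, the cycloaddition between the tethered pyrone and the push–pull vinyl sulfone may be slower than oligomerisation or thermal breakdown, and the cycloadduct may aromatise by expelling the aryloxide, which reopens the chain. The fallback sets out from 3 and comes back at 18; it runs the same cascade between two small partners at high concentration and closes the large ring afterwards at the ring C–ring D bridge. Aldehyde 3 is protected as dimethyl acetal F1 (HC(OMe)3, TsOH cat., MeOH) and its ester is converted into Weinreb amide F2 (conditions of step 5). Acylation of the dienolate of 10, aqueous HCl work-up (which frees the aldehyde) and DBU then give pyrone aldehyde F3. Heating F3 with an excess of the vinyl sulfone aldehyde F4 (made from 3-hydroxybenzaldehyde and 13 with N-methylmorpholine) should give dialdehyde F5 by intermolecular cycloaddition, CO2 loss and sulfinic acid loss; a regioisomer, if formed, can be removed at this stage. An intramolecular McMurry coupling with low-valent titanium (TiCl4, Zn, pyridine, THF, reflux, slow addition) should close the 18-membered ring as macrocyclic stilbene F6, and hydrogenation over Pd/C saturates the alkene and removes both benzyl groups to give 18.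

2. Step 7. Proton transfer from the acidic acylation product, or acylation at the α-carbon instead of the γ-carbon of the dienolate, may stop the pyrone annulation. The fallback sets out from 8 and comes back at 12. The dianion of 9 (NaH, then n-BuLi, THF, 0 °C) is acylated at C4 by 8 to give diketo ester F7. DBU in toluene at 80 °C closes the 4-hydroxy-2-pyrone F8. TMSCHN2 in MeOH/PhMe then methylates the acidic pyrone hydroxyl in the presence of the far less acidic phenol to give 12.

3. Step 11. Hydrogen abstraction from the ring C phenol may compete with oxidation of the ring A phenol and lead to radical coupling or over-oxidation. The fallback sets out from 18 and comes back at 19. The less hindered ring C phenol is silylated selectively (TBSCl 1.05 equiv, imidazole, DMF, 0 °C) to give mono-silyl ether F9. The remaining hindered ring A phenol is oxidised by Teuber oxidation with (KSO3)2NO (Fremy's salt, KH2PO4 buffer, acetone/H2O) to give silyl-protected quinone F10, and HF·pyridine in THF removes the silyl group to give 19.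

Further compounds
F1 | step 9 | methyl 3-{4-[2-(benzyloxy)-5-(dimethoxymethyl)phenoxy]phenyl}propanoate | COC(=O)CCc1ccc(cc1)Oc1cc(C(OC)OC)ccc1OCc1ccccc1
F2 | step 9 | 3-{4-[2-(benzyloxy)-5-(dimethoxymethyl)phenoxy]phenyl}-N-methoxy-N-methylpropanamide | CON(C)C(=O)CCc1ccc(cc1)Oc1cc(C(OC)OC)ccc1OCc1ccccc1
F3 | step 9 | 4-(benzyloxy)-3-(4-{2-[5-(benzyloxy)-4-methoxy-2-oxo-2H-pyran-6-yl]ethyl}phenoxy)benzaldehyde | COC1=CC(=O)OC(CCc2ccc(cc2)Oc2cc(C=O)ccc2OCc2ccccc2)=C1OCc1ccccc1
F4 | step 9 | 3-({(E)-2-[(4-methylphenyl)sulfonyl]ethenyl}oxy)benzaldehyde | Cc1ccc(cc1)S(=O)(=O)/C=C/Oc1cccc(C=O)c1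
F5 | step 9 | open-chain dialdehyde with benzene ring A (C1–OBn, C2–OMe, C5–O–(3-formylphenyl), C6–CH2CH2–ring B–O–ring C(OBn)(CHO)) | COc1ccc(Oc2cccc(C=O)c2)c(CCc2ccc(cc2)Oc2cc(C=O)ccc2OCc2ccccc2)c1OCc1ccccc1
F6 | step 9 | macrocyclic stilbene: 17 with a CH=CH bridge between ring C and ring D | COc1ccc2c(CCc3ccc(cc3)Oc3cc(ccc3OCc3ccccc3)C=Cc3cccc(c3)O2)c1OCc1ccccc1
F7 | step 7 | ethyl 4-(benzyloxy)-7-(4-{2-(benzyloxy)-5-[2-(3-hydroxyphenyl)ethyl]phenoxy}phenyl)-3,5-dioxoheptanoate | CCOC(=O)CC(=O)C(OCc1ccccc1)C(=O)CCc1ccc(cc1)Oc1cc(CCc2cccc(O)c2)ccc1OCc1ccccc1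
F8 | step 7 | 5-(benzyloxy)-6-[2-(4-{2-(benzyloxy)-5-[2-(3-hydroxyphenyl)ethyl]phenoxy}phenyl)ethyl]-4-hydroxy-2H-pyran-2-one | OC1=CC(=O)OC(CCc2ccc(cc2)Oc2cc(CCc3cccc(O)c3)ccc2OCc2ccccc2)=C1OCc1ccccc1
F9 | step 11 | 18 with the ring C hydroxyl as its tert-butyldimethylsilyl ether | COc1ccc2c(CCc3ccc(cc3)Oc3cc(ccc3O[Si](C)(C)C(C)(C)C)CCc3cccc(c3)O2)c1O
F10 | step 11 | 19 with the ring C hydroxyl as its tert-butyldimethylsilyl ether | COC1=CC(=O)C2=C(CCc3ccc(cc3)Oc3cc(ccc3O[Si](C)(C)C(C)(C)C)CCc3cccc(c3)O2)C1=O
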